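**Retrosynthetic overview**
1. Target 10 ⇐ its phenol O‑acetate 9; the acetyl group is removed last by chemoselective aminolysis.
2. 9 ⇐ C9–C10 of the docosanoyl chain, made by a crossed Kolbe electrolysis. Tetradecanoic acid 6 loses CO2 to give C10–C22 (tridecyl). The sebacic half‑ester 5 loses CO2 to give C1–C9 with the aryl‑propyl ester already in place. Two carboxylate‑derived carbons of like polarity are joined as radicals.
3. Enabling feature: C9 and C10 are unbranched CH2 carbons inside the saturated C2–C21 polymethylene chain, with no heteroatom, branch or π‑system next to either, so both correspond to primary alkyl radicals that are not oxidised further. C9 is the eighth CH2 from ester carbonyl C1, i.e. the ω‑carbon of sebacic acid. The only ring, the 1,4‑disubstituted benzene ring, is remote from C9 and carries its oxygen as an electron‑poor acetate.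
4. 5 ⇐ sebacic acid 4 + 4‑(3‑hydroxypropyl)phenyl acetate 3 (mono‑esterification); 3 ⇐ diol 1 by phenoxide‑selective acetylation.
5. No ring is formed in the route: the benzene ring is bought with 1.

Key step: step 3

Remark: the target has no stereocentre and no double‑bond geometry, so the main route needs no stereodescriptors; compounds 1, 4 and 6 are assumed to be purchased.

**Step 1**
Reactants: 1 3‑(4‑hydroxyphenyl)propan‑1‑ol
Product: 3 4‑(3‑hydroxypropyl)phenyl acetate, via sodium 4‑(3‑hydroxypropyl)phenolate 2 (not isolated)
Conditions: NaOH (1.05 equiv), H2O, 0 °C; then Ac2O (1.1 equiv), 0 °C, 15 min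
Reagents that add atoms: acetic anhydride CC(=O)OC(C)=O
Why: In aqueous NaOH only the phenol (pKa about 10) is ionised and the primary alcohol (pKa about 16) is not, so phenolate 2 should capture the anhydride much faster than water or the neutral alcohol, a Schotten–Baumann (Chattaway) phenol acetylation that leaves the 3‑hydroxypropyl group free.

**Step 2**
Reactants: 3 4‑(3‑hydroxypropyl)phenyl acetate; 4 decanedioic acid (sebacic acid, 4 equiv)
Product: 5 10‑{3‑[4‑(acetyloxy)phenyl]propoxy}‑10‑oxodecanoic acid
Conditions: DIC (1.1 equiv), DMAP (0.1 equiv), THF/CH2Cl2, 0 °C → rt; H2O quench, excess 4 filtered off from cold CH2Cl2, chromatography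
Reagents that add atoms: none
Why: Steglich (carbodiimide/DMAP) esterification of the unhindered primary alcohol, in which the fourfold excess of the symmetrical diacid should statistically hold the reaction at the mono‑ester while the aryl acetate is untouched under these near‑neutral conditions.

**Step 3**
Reactants: 5 10‑{3‑[4‑(acetyloxy)phenyl]propoxy}‑10‑oxodecanoic acid; 6 tetradecanoic acid (myristic acid, 4–5 equiv)
Product: 9 3‑[4‑(acetyloxy)phenyl]propyl docosanoate, via tridecyl radical 7 (not isolated), via 9‑{3‑[4‑(acetyloxy)phenyl]propoxy}‑9‑oxononyl radical 8 (not isolated)
Conditions: KOH (5 mol% of total CO2H, added to the acids first), MeOH (hexane co‑solvent), Pt anode/Pt cathode, undivided cell, constant current ca. 0.25 A cm⁻², 45–50 °C, periodic polarity reversal, stopped while still weakly acidic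
Reagents that add atoms: none
Why: Crossed Kolbe electrolysis: anodic one‑electron oxidation of the carboxylate groups of 5 and 6 at smooth platinum, with loss of CO2, gives the primary alkyl radicals 8 and 7 at high concentration in the anode layer, where their combination forms the C9–C10 bond while the cathode discharges the carboxyl protons as H2. The closest known reaction type is the classical crossed Kolbe coupling of a fatty acid with an alkyl hydrogen α,ω‑alkanedioate (half‑ester of adipic, suberic or sebacic acid), the standard electrochemical chain extension of fatty acids. No ring is closed and no stereocentre is created, so neither a closure mode nor stereocontrol arises. The step needs cross‑ over homo‑coupling, which the four‑ to fivefold excess of the cheap acid 6 secures for the valuable partner 5 (the by‑product hexacosane is a hydrocarbon and is removed on silica), and it needs the radical path over the two‑electron Hofer–Moest carbocation path, which is secured by both radicals being primary and unstabilised, together with platinum, high current density and a weakly acidic methanolic electrolyte. Chemoselectivity against oxidation of the arene is secured by the O‑acetyl group, which keeps the ring near the oxidation potential of a simple alkylbenzene (a free phenol or aryl ether would be oxidised first), and both ester groups should survive because the electrolyte stays buffered on the acidic side as long as free 6 remains.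

**Step 4**
Reactants: 9 3‑[4‑(acetyloxy)phenyl]propyl docosanoate
Product: 10 3‑(4‑hydroxyphenyl)propyl docosanoate
Conditions: pyrrolidine (3 equiv), THF, 0 °C → rt; aq. citric acid work‑up, recrystallisation
Reagents that add atoms: none
Why: Chemoselective aminolysis: the aryl acetate is an activated ester (phenoxide leaving group, pKa about 10) and should be cleaved by a secondary amine at room temperature, whereas the unactivated primary alkyl docosanoate (alkoxide leaving group) is inert to pyrrolidine under these conditions, so only the phenol is released.

**Compound list**
1 | 3‑(4‑hydroxyphenyl)propan‑1‑ol | OCCCc1ccc(O)cc1 | starting material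
2 | sodium 4‑(3‑hydroxypropyl)phenolate | [Na+].[O-]c1ccc(CCCO)cc1 | intermediate
3 | 4‑(3‑hydroxypropyl)phenyl acetate | CC(=O)Oc1ccc(CCCO)cc1 | intermediate
4 | decanedioic acid (sebacic acid) | OC(=O)CCCCCCCCC(=O)O | starting material
5 | 10‑{3‑[4‑(acetyloxy)phenyl]propoxy}‑10‑oxodecanoic acid | OC(=O)CCCCCCCCC(=O)OCCCc1ccc(OC(C)=O)cc1 | intermediate
6 | tetradecanoic acid (myristic acid) | CCCCCCCCCCCCCC(=O)O | starting material
7 | tridecyl radical | [CH2]CCCCCCCCCCCC | intermediate
8 | 9‑{3‑[4‑(acetyloxy)phenyl]propoxy}‑9‑oxononyl radical | [CH2]CCCCCCCC(=O)OCCCc1ccc(OC(C)=O)cc1 | intermediate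
9 | 3‑[4‑(acetyloxy)phenyl]propyl docosanoate | CCCCCCCCCCCCCCCCCCCCCC(=O)OCCCc1ccc(OC(C)=O)cc1 | intermediate
10 | 3‑(4‑hydroxyphenyl)propyl docosanoate | CCCCCCCCCCCCCCCCCCCCCC(=O)OCCCc1ccc(O)cc1 | target

**Summary**
Total step count: 4. Longest linear sequence: 4 steps (1 → 3 → 5 → 9 → 10).

Steps most likely to fail:

1. Step 3 (crossed Kolbe electrolysis). What may go wrong: passivation of the anode by the waxy long‑chain products, predominance of symmetrical coupling, over‑oxidation of the radicals to cations or oxidation of the arene, and methanolysis of the ester groups if the electrolyte drifts alkaline. Fallback: the same C9–C10 bond is made as an alkene by olefin cross‑metathesis and then saturated. The fallback sets out from compound 3. Esterification with dec‑9‑enoic acid (DIC, DMAP, CH2Cl2) should give 3‑[4‑(acetyloxy)phenyl]propyl dec‑9‑enoate F1. Cross‑metathesis of this with excess tetradec‑1‑ene (Grubbs second‑generation catalyst, CH2Cl2, 40 °C) should give 3‑[4‑(acetyloxy)phenyl]propyl docos‑9‑enoate F2 as an E/Z mixture. Hydrogenation (H2, Pd/C, EtOAc) saturates C9=C10 and comes back to the route at compound 9.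

2. Step 2 (statistical mono‑esterification). What may go wrong: esterification at both carboxyl groups to the symmetrical diester, incomplete separation of the half‑ester from excess diacid, and DMAP‑mediated acetyl transfer from the phenol oxygen to the primary alcohol. Fallback: a diacid that is differentiated beforehand. The fallback sets out from compound 3. Coupling with commercial 10‑tert‑butoxy‑10‑oxodecanoic acid (DIC, DMAP, CH2Cl2) should give tert‑butyl 3‑[4‑(acetyloxy)phenyl]propyl decanedioate F3. Acidolysis of the tert‑butyl ester alone (TFA, CH2Cl2, rt) comes back to the route at compound 5.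

3. Step 1 (phenol‑selective acetylation). What may go wrong: loss of site selectivity through acetylation of the primary alcohol, intermolecular acetyl migration, or hydrolysis of the aryl acetate in the basic aqueous medium. Fallback: the order of events is reversed, and selectivity is taken from the inertness of phenols in acid‑catalysed esterification. The fallback sets out from compound 1. Fischer esterification with excess 4 (TsOH cat., toluene/dioxane, reflux, Dean–Stark) should esterify only the aliphatic hydroxyl and give 10‑[3‑(4‑hydroxyphenyl)propoxy]‑10‑oxodecanoic acid F4. Acetylation of the phenol (Ac2O, pyridine, then aqueous hydrolysis of the mixed anhydride) comes back to the route at compound 5, bypassing compound 3.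

**Further compounds**
F1 | step 3 | 3‑[4‑(acetyloxy)phenyl]propyl dec‑9‑enoate | C=CCCCCCCCC(=O)OCCCc1ccc(OC(C)=O)cc1
F2 | step 3 | 3‑[4‑(acetyloxy)phenyl]propyl (E)‑docos‑9‑enoate (E/Z mixture, E isomer shown) | CCCCCCCCCCCC/C=C/CCCCCCCC(=O)OCCCc1ccc(OC(C)=O)cc1
F3 | step 2 | tert‑butyl 3‑[4‑(acetyloxy)phenyl]propyl decanedioate | CC(C)(C)OC(=O)CCCCCCCCC(=O)OCCCc1ccc(OC(C)=O)cc1
F4 | step 1 | 10‑[3‑(4‑hydroxyphenyl)propoxy]‑10‑oxodecanoic acid | OC(=O)CCCCCCCCC(=O)OCCCc1ccc(O)cc1
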